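**Retrosynthetic overview** (disconnections listed in the order the bonds are made)

1. The only ring of the target, the quinone carbocycle, is made once: a polyketide-type C2→C7 aldol closure of an open tetraketide chain with loss of CO2, then oxidation up to the hydroxyquinone.
2. Chain (C7–C8 acyl bond): the (R)-3-silyloxytetradecanoyl starter (1 → 2 → 3) plus the triketide 4-methoxy-6-methyl-2H-pyran-2-one 4 (as anion 5) gives the masked tetraketide 6; the O-methyl group comes in with 4.
3. Ring formation: 6 → open chain 7 → benzoic acid 8 → resorcinol monomethyl ether 9. The purchased pyranone ring is opened in this step; no other ring is formed.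
4. Oxygenation and acetate: 9 → quinone 10 (para oxidation) → tetraacetate 11 (Thiele–Winter, which also installs the side-chain acetate) → triol 12 → target 13.
5. Stereocentre: set at the start by ketone hydrogenation (1 → 2) and not touched afterwards.

Assumption: 1 and 4 are bought as catalogue chemicals; the stereocentre is (R), as the given SMILES encodes.

**Step 1**
Reactants: 1 methyl 3-oxotetradecanoate
Product: 2 methyl (3R)-3-hydroxytetradecanoate
Conditions: H2 (50 atm), RuCl2[(R)-BINAP] (0.1 mol %), MeOH, 60 °C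
Reagents that add atoms: none
Why: Noyori asymmetric hydrogenation of a β-keto ester, in which the ester chelates ruthenium and the (R)-BINAP ligand directs hydride to one ketone face, giving the (R)-carbinol (typically ≥97 % ee), the only stereocentre of the target.

**Step 2**
Reactants: 2 methyl (3R)-3-hydroxytetradecanoate
Product: 3 methyl (3R)-3-[(tert-butyldimethylsilyl)oxy]tetradecanoate
Conditions: TBSCl (1.2 equiv), imidazole (2.5 equiv), DMF, rt
Reagents that add atoms: tert-butyldimethylsilyl chloride, CC(C)(C)[Si](C)(C)Cl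
Why: Imidazole-promoted O-silylation masks the carbinol so that the later ortho-carboxylic acid cannot lactonise onto it and the β-oxygen is a poor leaving group; the configuration is untouched.

**Step 3**
Reactants: 3 methyl (3R)-3-[(tert-butyldimethylsilyl)oxy]tetradecanoate; 4 4-methoxy-6-methyl-2H-pyran-2-one
Product: 6 6-[(4R)-4-[(tert-butyldimethylsilyl)oxy]-2-oxopentadecyl]-4-methoxy-2H-pyran-2-one, via lithiated pyranone 5 (not isolated)
Conditions: 4 (2.2 equiv), LiN(SiMe3)2 (2.2 equiv), THF, −78 °C; then 3 (1.0 equiv), −78 → −30 °C; aq. NH4Cl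
Reagents that add atoms: none
Why: Claisen-type C-acylation of the vinylogous 6-methyl anion of the triketide pyranone by the starter ester; two equivalents of anion are used because 6 is deprotonated at its doubly activated CH2, which also protects the β-silyloxy ketone from elimination.

**Step 4**
Reactants: 6 6-[(4R)-4-[(tert-butyldimethylsilyl)oxy]-2-oxopentadecyl]-4-methoxy-2H-pyran-2-one
Product: 9 3-[(2R)-2-[(tert-butyldimethylsilyl)oxy]tridecyl]-5-methoxyphenol, via ring-opened methoxy-dioxo-enoic acid 7 (not isolated), via hydroxy-methoxy-benzoic acid 8 (not isolated)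
Conditions: KOH (2 M), MeOH/H2O 1:1, Ar, rt, 24 h; AcOH to pH 5 at 0 °C, extract into toluene; then toluene/AcOH 10:1, 100 °C, 3 h
Reagents that add atoms: none
Why: Proposed new method: hydroxide opens the 2-pyranone at its lactone carbonyl to carboxylate 7, an open tetraketide whose C3 oxygen is already a methyl enol ether; its C4-deprotonated dienolate attacks the C7 ketone through C2 (six-membered intramolecular aldol condensation, the C2→C7 closure of alkylresorcinol formation, with the carboxylate unable to undergo the rival Claisen closure), water is lost to give arene 8, and acid-assisted ipso-protonation para to OH and ortho to OMe then expels CO2 (protodecarboxylation), taking the hydroxide oxygen with it; C7 stays inside a β-diketonate until the ring closes, so C8 is not enolised and the β-silyloxy stereocentre is neither eliminated nor epimerised; closest known reaction type: hydroxide-induced ring opening and aldol aromatisation of 6-(2-oxoalkyl)-4-hydroxy-2-pyranones to 6-substituted β-resorcylic acids, followed by their thermal decarboxylation to 5-substituted resorcinols.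

**Step 5**
Reactants: 9 3-[(2R)-2-[(tert-butyldimethylsilyl)oxy]tridecyl]-5-methoxyphenol
Product: 10 2-[(2R)-2-[(tert-butyldimethylsilyl)oxy]tridecyl]-6-methoxycyclohexa-2,5-diene-1,4-dione
Conditions: (KO3S)2NO (2.5 equiv), KH2PO4 buffer (pH 6), MeN(C8H17)3Cl (5 mol %), CH2Cl2/H2O, rt
Reagents that add atoms: potassium nitrosodisulfonate, [K+].[K+].[O]N(S(=O)(=O)[O-])S(=O)(=O)[O-]
Why: Teuber oxidation, in which one nitrosodisulfonate radical abstracts the phenolic hydrogen and a second couples at the free para carbon (between OMe and the side chain) to give the 2-methoxy-6-alkyl-1,4-benzoquinone; the silyl ether and the stereocentre are inert at pH 6.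

**Step 6**
Reactants: 10 2-[(2R)-2-[(tert-butyldimethylsilyl)oxy]tridecyl]-6-methoxycyclohexa-2,5-diene-1,4-dione
Product: 11 (2R)-1-[2,3,6-tris(acetyloxy)-5-methoxyphenyl]tridecan-2-yl acetate
Conditions: Ac2O (solvent), H2SO4 (cat.), 0 °C → rt, 6 h; ice-water
Reagents that add atoms: acetic anhydride, CC(=O)OC(C)=O
Why: Thiele–Winter acetoxylation, in which acetate adds to the ring CH next to the alkyl-bearing carbon (para to the methoxy carbon, β to the carbonyl that is not a vinylogous ester) and the hydroquinone is peracetylated, while the same acid converts the secondary silyl ether into the acetate by Si–O cleavage, so the side-chain acetate forms with retention.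

**Step 7**
Reactants: 11 (2R)-1-[2,3,6-tris(acetyloxy)-5-methoxyphenyl]tridecan-2-yl acetate
Product: 13 (2R)-1-(2-hydroxy-5-methoxy-3,6-dioxocyclohexa-1,4-dien-1-yl)tridecan-2-yl acetate (target CNP0258436.1), via triol 12 (not isolated)
Conditions: K2CO3 (0.2 equiv), MeOH, Ar, 0 °C, 30 min; then HCl (aq.) to pH 3, FeCl3 (2.2 equiv), EtOAc/H2O, rt
Reagents that add atoms: none
Why: Base-catalysed transesterification removes only the three aryl acetates (phenoxide leaving groups, far faster than the secondary alkyl acetate at 0 °C), and FeCl3 oxidises the resulting 1,2,4-triol to the 2-hydroxy-1,4-benzoquinone, its stable tautomer, which is the target.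

**Compound list**

1 | methyl 3-oxotetradecanoate | CCCCCCCCCCCC(=O)CC(=O)OC | starting material
2 | methyl (3R)-3-hydroxytetradecanoate | CCCCCCCCCCC[C@H](CC(=O)OC)O | intermediate
3 | methyl (3R)-3-[(tert-butyldimethylsilyl)oxy]tetradecanoate | CCCCCCCCCCC[C@H](CC(=O)OC)O[Si](C)(C)C(C)(C)C | intermediate
4 | 4-methoxy-6-methyl-2H-pyran-2-one | CC1=CC(OC)=CC(=O)O1 | starting material
5 | 6-(lithiomethyl)-4-methoxy-2H-pyran-2-one | [Li]CC1=CC(OC)=CC(=O)O1 | intermediate
6 | 6-[(4R)-4-[(tert-butyldimethylsilyl)oxy]-2-oxopentadecyl]-4-methoxy-2H-pyran-2-one | CCCCCCCCCCC[C@H](CC(=O)CC1=CC(OC)=CC(=O)O1)O[Si](C)(C)C(C)(C)C | intermediate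
7 | (2E,9R)-9-[(tert-butyldimethylsilyl)oxy]-3-methoxy-5,7-dioxoicos-2-enoic acid (potassium salt in the flask) | CCCCCCCCCCC[C@H](CC(=O)CC(=O)C/C(OC)=C\C(O)=O)O[Si](C)(C)C(C)(C)C | intermediate
8 | 2-[(2R)-2-[(tert-butyldimethylsilyl)oxy]tridecyl]-4-hydroxy-6-methoxybenzoic acid | CCCCCCCCCCC[C@H](CC1=CC(O)=CC(OC)=C1C(O)=O)O[Si](C)(C)C(C)(C)C | intermediate
9 | 3-[(2R)-2-[(tert-butyldimethylsilyl)oxy]tridecyl]-5-methoxyphenol | CCCCCCCCCCC[C@H](CC1=CC(O)=CC(OC)=C1)O[Si](C)(C)C(C)(C)C | intermediate
10 | 2-[(2R)-2-[(tert-butyldimethylsilyl)oxy]tridecyl]-6-methoxycyclohexa-2,5-diene-1,4-dione | CCCCCCCCCCC[C@H](CC1=CC(=O)C=C(OC)C1=O)O[Si](C)(C)C(C)(C)C | intermediate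
11 | (2R)-1-[2,3,6-tris(acetyloxy)-5-methoxyphenyl]tridecan-2-yl acetate | CCCCCCCCCCC[C@H](CC1=C(OC(C)=O)C(OC(C)=O)=CC(OC)=C1OC(C)=O)OC(C)=O | intermediate
12 | (2R)-1-(2,3,6-trihydroxy-5-methoxyphenyl)tridecan-2-yl acetate | CCCCCCCCCCC[C@H](CC1=C(O)C(O)=CC(OC)=C1O)OC(C)=O | intermediate
13 | (2R)-1-(2-hydroxy-5-methoxy-3,6-dioxocyclohexa-1,4-dien-1-yl)tridecan-2-yl acetate | CCCCCCCCCCC[C@H](CC1=C(O)C(=O)C=C(OC)C1=O)OC(C)=O | target

**Totals**

Total step count: 7. Longest linear sequence: 7 steps (1 → 13; 4 is bought).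

**Steps most likely to fail**

Step 4 (pyranone-to-arene ring transformation with decarboxylation). The enol-ether carbon C2 may be too weak a nucleophile, a 4-pyranone may form by loss of methoxide, or the silyl ether may be lost before CO2 (which would give a lactone). The fallback sets out from 3 and comes back at 9. Compound 3 acylates the dianion of triacetic acid lactone (4-hydroxy-6-methyl-2H-pyran-2-one, 2.2 equiv, LiN(iPr)2 4.4 equiv, THF, −78 → 0 °C) to give 6-[(4R)-4-[(tert-butyldimethylsilyl)oxy]-2-oxopentadecyl]-4-hydroxy-2H-pyran-2-one F1. Aqueous KOH (2 M, rt) then effects the established ring opening and C2→C7 aldol, in which C2 is a true active methylene, to give 2-[(2R)-2-[(tert-butyldimethylsilyl)oxy]tridecyl]-4,6-dihydroxybenzoic acid F2. Warming in toluene/AcOH expels CO2 and gives 5-[(2R)-2-[(tert-butyldimethylsilyl)oxy]tridecyl]benzene-1,3-diol F3. Mono-O-methylation (MeI 1.0 equiv, K2CO3, acetone; statistical, about 45 %, recovered F3 recycled) rejoins the route at 9.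

Step 3 (acylation of the lithiated pyranone by an enolisable β-silyloxy ester). Proton transfer or elimination may lower the yield. The fallback sets out from 3 and comes back at 6, replacing the Claisen acylation by aldol addition and oxidation. Compound 3 is reduced with iBu2AlH (CH2Cl2, −78 °C) to (3R)-3-[(tert-butyldimethylsilyl)oxy]tetradecanal F4. Anion 5 (from 4 and LiN(SiMe3)2, THF, −78 °C) adds to it to give 6-[(4R)-4-[(tert-butyldimethylsilyl)oxy]-2-hydroxypentadecyl]-4-methoxy-2H-pyran-2-one F5 as a mixture of carbinol epimers. Dess–Martin periodinane (NaHCO3, CH2Cl2) oxidises the new carbinol to ketone 6.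

Step 6 (Thiele–Winter acetoxylation with concurrent silyl-to-acetate exchange). The regiochemistry of acetate addition or the acetolysis of the silyl ether may fail, or the side-chain oxygen may add to the activated quinone. The fallback sets out from 10 and comes back at 13, installing the ring hydroxyl through an epoxide instead. HF (48 % aq.)/MeCN at 0 °C gives 2-[(2R)-2-hydroxytridecyl]-6-methoxycyclohexa-2,5-diene-1,4-dione F6. AcCl/2,6-lutidine (CH2Cl2, 0 °C) gives (2R)-1-(5-methoxy-3,6-dioxocyclohexa-1,4-dien-1-yl)tridecan-2-yl acetate F7. Nucleophilic epoxidation of the alkyl-substituted double bond (t-BuOOH, cat. DBU, CH2Cl2, 0 °C), the one not deactivated by the methoxy group, gives (2R)-1-(3-methoxy-2,5-dioxo-7-oxabicyclo[4.1.0]hept-3-en-1-yl)tridecan-2-yl acetate F8 as epoxide epimers. Acid-mediated epoxide-to-hydroxyquinone isomerisation (cat. H2SO4 in AcOH, or silica gel, rt) gives 13 directly.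

**Further compounds**

F1 | step 4 | 6-[(4R)-4-[(tert-butyldimethylsilyl)oxy]-2-oxopentadecyl]-4-hydroxy-2H-pyran-2-one | CCCCCCCCCCC[C@H](CC(=O)CC1=CC(O)=CC(=O)O1)O[Si](C)(C)C(C)(C)C
F2 | step 4 | 2-[(2R)-2-[(tert-butyldimethylsilyl)oxy]tridecyl]-4,6-dihydroxybenzoic acid | CCCCCCCCCCC[C@H](CC1=CC(O)=CC(O)=C1C(O)=O)O[Si](C)(C)C(C)(C)C
F3 | step 4 | 5-[(2R)-2-[(tert-butyldimethylsilyl)oxy]tridecyl]benzene-1,3-diol | CCCCCCCCCCC[C@H](CC1=CC(O)=CC(O)=C1)O[Si](C)(C)C(C)(C)C
F4 | step 3 | (3R)-3-[(tert-butyldimethylsilyl)oxy]tetradecanal | CCCCCCCCCCC[C@H](CC=O)O[Si](C)(C)C(C)(C)C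
F5 | step 3 | 6-[(4R)-4-[(tert-butyldimethylsilyl)oxy]-2-hydroxypentadecyl]-4-methoxy-2H-pyran-2-one (carbinol epimers) | CCCCCCCCCCC[C@H](CC(O)CC1=CC(OC)=CC(=O)O1)O[Si](C)(C)C(C)(C)C
F6 | step 6 | 2-[(2R)-2-hydroxytridecyl]-6-methoxycyclohexa-2,5-diene-1,4-dione | CCCCCCCCCCC[C@H](CC1=CC(=O)C=C(OC)C1=O)O
F7 | step 6 | (2R)-1-(5-methoxy-3,6-dioxocyclohexa-1,4-dien-1-yl)tridecan-2-yl acetate | CCCCCCCCCCC[C@H](CC1=CC(=O)C=C(OC)C1=O)OC(C)=O
F8 | step 6 | (2R)-1-(3-methoxy-2,5-dioxo-7-oxabicyclo[4.1.0]hept-3-en-1-yl)tridecan-2-yl acetate (epoxide epimers) | CCCCCCCCCCC[C@H](CC12OC1C(=O)C=C(OC)C2=O)OC(C)=O
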